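**Plan**

- Retrosynthesis: the S–O bond of the 3-sulfate and the two benzyl C–O bonds are cut first, then the C3–O bond. This leads back to a 5,4'-dibenzylated flavone that carries hydrogen at C3.
- That flavone is cut three times at C2 (O1–C2, C2–C3, C2–C1'). C2 is the one carbon of ring C bonded to the ring A oxygen O1, to C3 and to C1' of ring B, so carbon monoxide can supply it between a ring A ortho-hydroxyacetophenone and a ring B aryl bromide.
- Forward: rings A and B are bought and benzylated. Ring C closes in one carbonylative cascade (C1'–C2, then C2–C3, then O1–C2). C3 is then hydroxylated, the 3-OH sulfated and the benzyl groups removed.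
- Stereochemistry: the target has no stereocenter. The only stereocenters on the way (hemiketal C2, epoxide C2/C3) are racemic and are erased by dehydration or aromatisation.

Key step: step 3

Remark: the target is drawn as the free hydrogen sulfate. Aryl hydrogen sulfates hydrolyse under their own acidity, so the sulfate is carried and stored as its sodium salt and the acid form is released cold in the last operation.

**Route**

Step 1
Reactants: 1 2',6'-dihydroxy-4'-methoxyacetophenone; 2 benzyl bromide
Product: 3 1-[2-(benzyloxy)-6-hydroxy-4-methoxyphenyl]ethanone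
Conditions: BnBr (1.05 equiv), K2CO3, acetone, reflux
Reagents that add atoms: none
Why: Williamson etherification; the two hydroxyls of 1 are equivalent, and after the first benzylation the remaining one is locked in a hydrogen bond to the acetyl carbonyl and reacts far more slowly, so about one equivalent of 2 should stop at the monoether.

Step 2
Reactants: 4 4-bromo-2-methoxyphenol; 2 benzyl bromide
Product: 5 1-(benzyloxy)-4-bromo-2-methoxybenzene
Conditions: BnBr, K2CO3, DMF, rt
Reagents that add atoms: none
Why: Williamson etherification of an unhindered phenol; the aryl bromide is inert to K2CO3 in DMF at room temperature.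

Step 3
Reactants: 3 1-[2-(benzyloxy)-6-hydroxy-4-methoxyphenyl]ethanone; 5 1-(benzyloxy)-4-bromo-2-methoxybenzene; 6 carbon monoxide
Product: 10 5,4'-bis(benzyloxy)-7,3'-dimethoxyflavone, via aryl ester 7 (not isolated), via 1,3-diketone 8 (not isolated), via hemiketal 9 (not isolated)
Conditions: Pd(OAc)2 (cat.), n-BuP(1-Ad)2 (cat.), DBU (3 equiv), CO (10 bar), DMSO, 110 °C
Reagents that add atoms: none
Why: Zerovalent palladium, formed from Pd(OAc)2 and the bulky electron-rich di(1-adamantyl)-n-butylphosphine, adds oxidatively to the C–Br bond of 5, and CO insertion gives an aroylpalladium bromide that the DBU-generated phenoxide of 3 intercepts, giving aryl ester 7 and the C1'–C2 bond. DBU then enolises the acetyl group and the enolate attacks the neighbouring ester carbonyl through a six-membered transition state (Baker–Venkataraman O-to-C acyl shift), which makes C2–C3 and gives 1,3-diketone 8. The phenol set free adds to the aryl ketone in a 6-exo-trig closure to hemiketal 9 (O1–C2, ring C), and loss of water gives the aromatic pyranone of 10. The closest known reaction type is the palladium-catalysed carbonylative coupling of 2-hydroxyacetophenones with aryl bromides and CO under DBU to give flavones. No stereocenter remains, because the hemiketal carbon of 9 becomes sp2 on dehydration. The step needs chemoselective capture of the aroylpalladium by one phenol and a single closure site, which the benzyl ether on the other ortho oxygen secures, while the hydrogen-bonded ortho-hydroxyketone holds the phenol oxygen and the methyl group side by side for the acyl shift.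

Step 4
Reactants: 10 5,4'-bis(benzyloxy)-7,3'-dimethoxyflavone
Product: 12 5,4'-bis(benzyloxy)-3-hydroxy-7,3'-dimethoxyflavone, via flavone 2,3-epoxide 11 (not isolated)
Conditions: DMDO (acetone solution), CH2Cl2, 0 °C to rt; then p-TsOH·H2O (cat.), CH2Cl2, rt
Reagents that add atoms: dimethyldioxirane, CC1(C)OO1
Why: Dioxirane epoxidation of the C2=C3 bond gives the racemic cis-fused epoxide 11, which under acid opens at C2 (cation stabilised by O1 and ring B) and loses the C3 proton to give the flavonol, the known dioxirane route from flavones to 3-hydroxyflavones; the benzyl and methyl ethers should survive at low temperature and both transient stereocenters vanish.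

Step 5
Reactants: 12 5,4'-bis(benzyloxy)-3-hydroxy-7,3'-dimethoxyflavone
Product: 13 sodium 5,4'-bis(benzyloxy)-7,3'-dimethoxyflavon-3-yl sulfate
Conditions: SO3·pyridine (excess), pyridine, 50 °C; then aq. NaHCO3; C18 reversed-phase chromatography (H2O–MeOH)
Reagents that add atoms: sulfur trioxide–pyridine complex, [O-]S(=O)(=O)[n+]1ccccc1; sodium hydrogen carbonate, [Na+].OC([O-])=O
Why: O-sulfation of the only free hydroxyl with a sulfur trioxide–amine complex, the regiochemistry being fixed by the benzyl ethers at O5 and O4'; exchange to the sodium salt keeps pyridine, which retards benzyl ether hydrogenolysis, out of the next step.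

Step 6
Reactants: 13 sodium 5,4'-bis(benzyloxy)-7,3'-dimethoxyflavon-3-yl sulfate
Product: 15 rhamnazin 3-O-sulfate in its hydrogen sulfate form, via sodium salt 14 (not isolated)
Conditions: H2 (1 atm), Pd/C, MeOH–THF, rt; filter; then aq. HCl (1.0 equiv), 0 °C; C18 desalting (H2O, then MeOH), cold lyophilisation
Reagents that add atoms: none
Why: Hydrogenolysis of both aryl benzyl ethers over Pd/C under neutral conditions, which aryl sulfate salts, aryl methyl ethers and the tetrasubstituted C2=C3 bond of the pyranone should tolerate, followed by protonation of the sulfate with one equivalent of HCl in the cold.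

**Compound list**

1 | 2',6'-dihydroxy-4'-methoxyacetophenone | CC(=O)c1c(O)cc(OC)cc1O | starting material
2 | benzyl bromide | BrCc1ccccc1 | starting material
3 | 1-[2-(benzyloxy)-6-hydroxy-4-methoxyphenyl]ethanone | CC(=O)c1c(O)cc(OC)cc1OCc1ccccc1 | intermediate
4 | 4-bromo-2-methoxyphenol | COc1cc(Br)ccc1O | starting material
5 | 1-(benzyloxy)-4-bromo-2-methoxybenzene | COc1cc(Br)ccc1OCc1ccccc1 | intermediate
6 | carbon monoxide | [C-]#[O+] | starting material
7 | aryl ester, 2-acetyl-3-(benzyloxy)-5-methoxyphenyl 4-(benzyloxy)-3-methoxybenzoate (forms in the flask in step 3) | CC(=O)c1c(OC(=O)c2ccc(OCc3ccccc3)c(OC)c2)cc(OC)cc1OCc1ccccc1 | intermediate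
8 | 1,3-diketone, 1-[2-(benzyloxy)-6-hydroxy-4-methoxyphenyl]-3-[4-(benzyloxy)-3-methoxyphenyl]propane-1,3-dione (forms in the flask in step 3) | COc1cc(O)c(C(=O)CC(=O)c2ccc(OCc3ccccc3)c(OC)c2)c(OCc2ccccc2)c1 | intermediate
9 | hemiketal, racemic 5-(benzyloxy)-2-[4-(benzyloxy)-3-methoxyphenyl]-2-hydroxy-7-methoxychroman-4-one (forms in the flask in step 3) | COc1cc(OCc2ccccc2)c2c(c1)OC(O)(c1ccc(OCc3ccccc3)c(OC)c1)CC2=O | intermediate
10 | 5,4'-bis(benzyloxy)-7,3'-dimethoxyflavone, 5-(benzyloxy)-2-[4-(benzyloxy)-3-methoxyphenyl]-7-methoxy-4H-chromen-4-one | COc1cc(OCc2ccccc2)c2c(=O)cc(-c3ccc(OCc4ccccc4)c(OC)c3)oc2c1 | intermediate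
11 | flavone 2,3-epoxide of 10, cis-fused oxirane across C2–C3, racemic, one enantiomer drawn (forms in the flask in step 4) | COc1cc(OCc2ccccc2)c2c(c1)O[C@]1(c3ccc(OCc4ccccc4)c(OC)c3)O[C@@H]1C2=O | intermediate
12 | 5,4'-bis(benzyloxy)-3-hydroxy-7,3'-dimethoxyflavone | COc1cc(OCc2ccccc2)c2c(=O)c(O)c(-c3ccc(OCc4ccccc4)c(OC)c3)oc2c1 | intermediate
13 | sodium 5-(benzyloxy)-2-[4-(benzyloxy)-3-methoxyphenyl]-7-methoxy-4-oxo-4H-chromen-3-yl sulfate | COc1cc(OCc2ccccc2)c2c(=O)c(OS(=O)(=O)[O-])c(-c3ccc(OCc4ccccc4)c(OC)c3)oc2c1.[Na+] | intermediate
14 | sodium 5-hydroxy-2-(4-hydroxy-3-methoxyphenyl)-7-methoxy-4-oxo-4H-chromen-3-yl sulfate, sodium salt of the target (forms in the flask in step 6) | COc1cc(O)c2c(=O)c(OS(=O)(=O)[O-])c(-c3ccc(O)c(OC)c3)oc2c1.[Na+] | intermediate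
15 | rhamnazin 3-O-sulfate, 5-hydroxy-2-(4-hydroxy-3-methoxyphenyl)-7-methoxy-4-oxo-4H-chromen-3-yl hydrogen sulfate | COc1cc(O)c2c(=O)c(OS(=O)(=O)O)c(-c3ccc(O)c(OC)c3)oc2c1 | target

**Count**

Total steps: 6. Longest linear sequence: 5 steps (1 → 3 → 10 → 12 → 13 → 15); step 2 supplies the ring B partner in parallel.

**Steps most likely to fail**

Step 3. Oxidative addition into the electron-rich, para-alkoxy aryl bromide may be slow enough that CO-saturated palladium aggregates to inactive metal. The cascade may also stall after O-acylation, because enolisation next to the chelated, doubly ortho-substituted ketone is slow. The fallback brings C2 in as an aldehyde carbon and closes ring C oxidatively. It sets out from 3: Claisen–Schmidt condensation with purchased 4-(benzyloxy)-3-methoxybenzaldehyde F1 (KOH, EtOH, rt) should give the (E)-chalcone F2. Heating F2 with catalytic I2 in DMSO at about 120 °C should bring about oxa-Michael closure and dehydrogenation, and the route is rejoined at flavone 10.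

Step 4. The dioxirane may oxidise the benzylic C–H bonds of the two benzyl ethers or the electron-rich rings before the electron-poor chromone double bond is fully epoxidised. The fallback makes C3 the nucleophile instead. It sets out from 10: LiN(i-Pr)2 in THF at −78 °C should remove the C3 proton next to the carbonyl to give the 3-lithioflavone F3. B(OMe)3 traps it as the dimethyl flavon-3-ylboronate F4, and AcOH with aqueous H2O2 oxidises the C–B bond, so the route is rejoined at flavonol 12.

Step 6. Hydrogenolysis may stall on the anionic sulfate salt through catalyst inhibition or poor solubility, and adventitious acid in methanol may solvolyse the sulfate monoester before both benzyl groups are gone. The fallback carries the sulfate through debenzylation as a neutral neopentyl diester. It sets out from 12: NaN(SiMe3)2 and neopentyl chlorosulfate in THF (−78 °C to rt) should give the neopentyl sulfate diester F5. H2 over Pd/C in EtOAc–MeOH removes both benzyl ethers to give the dihydroxy diester F6. NaN3 in DMF at 70 °C then displaces the sulfate from the neopentyl carbon (the azide by-product is kept in solution), and the route is rejoined at sodium salt 14 for the cold acid release to 15.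

**Further compounds**

F1 | step 3 | 4-(benzyloxy)-3-methoxybenzaldehyde (purchased) | COc1cc(C=O)ccc1OCc1ccccc1
F2 | step 3 | (E)-1-[2-(benzyloxy)-6-hydroxy-4-methoxyphenyl]-3-[4-(benzyloxy)-3-methoxyphenyl]prop-2-en-1-one | COc1cc(O)c(C(=O)/C=C/c2ccc(OCc3ccccc3)c(OC)c2)c(OCc2ccccc2)c1
F3 | step 4 | 5,4'-bis(benzyloxy)-3-lithio-7,3'-dimethoxyflavone | COc1cc(OCc2ccccc2)c2c(=O)c([Li])c(-c3ccc(OCc4ccccc4)c(OC)c3)oc2c1
F4 | step 4 | dimethyl [5,4'-bis(benzyloxy)-7,3'-dimethoxyflavon-3-yl]boronate | COB(OC)c1c(-c2ccc(OCc3ccccc3)c(OC)c2)oc2cc(OC)cc(OCc3ccccc3)c2c1=O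
F5 | step 6 | 5,4'-bis(benzyloxy)-7,3'-dimethoxyflavon-3-yl neopentyl sulfate | COc1cc(OCc2ccccc2)c2c(=O)c(OS(=O)(=O)OCC(C)(C)C)c(-c3ccc(OCc4ccccc4)c(OC)c3)oc2c1
F6 | step 6 | 5,4'-dihydroxy-7,3'-dimethoxyflavon-3-yl neopentyl sulfate | COc1cc(O)c2c(=O)c(OS(=O)(=O)OCC(C)(C)C)c(-c3ccc(O)c(OC)c3)oc2c1
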